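**Plan**
Retrosynthesis: the C1–C10 oxirane with its C14 methyl on the ten-membered ring is read as the oxide of an E-trisubstituted C1=C10 alkene, so the epoxide oxygen is removed first, then the O8 acyl bond and the lactone bond O6–C12 (back to a 2-methylene-1,4-diol).
The C1=C10 bond of the ten-membered ring is then cut to a C1 dienal and a C10 methyl ketone, and the open chain is cut at C3–C4 (Stille), C8–C9 (allylation), C11–C13 (methylenation) and C6–C7 (aldol).
Forward: aldol union C6–C7 with closure of a trans γ-lactone (first ring), allylation at C8, methylenation, reductive opening to the silylated diol, Wacker oxidation and Stille coupling to the keto-dienal, titanium closure of the ten-membered ring, oxidative re-closure of the lactone, acylation at O8, epoxidation last.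
Stereochemistry: C6 and C7 from the (S)-4-benzyloxazolidinone (syn aldol), C8 from the isopinocampheyl allylborane, 4Z and 2Z from hydroalumination of the two propargylic alcohols, 1(10)E from the titanium coupling, C1/C10 from peripheral peracid attack, and the ester stereocentres from a Sharpless epoxidation of tiglyl alcohol.

Key step: step 16

Remark: atoms carry germacranolide numbers throughout (ring C1–C10, lactone C11–C13 closed to O6, C14 on C10, C15 on C4). The acyl group is taken as drawn, the (2S,3R)-epoxide of a tiglate. Descriptors of C6 and C7 change along the route only through priority changes, not through inversion.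

Step 1
Reactants: 1 but-2-yn-1-ol
Product: 2 (Z)-3-iodobut-2-en-1-ol
Conditions: NaAlH2(OCH2CH2OMe)2 (Red-Al), THF, 0 °C to rt; then I2, THF, −78 to 0 °C
Reagents that add atoms: iodine, II
Why: Alkoxide-directed trans-hydroalumination puts aluminium on the carbon distal to the CH2O group (later C4) inside a five-membered alanate, and iodinolysis with retention should give the Z iodoalkene that becomes C4=C5.

Step 2
Reactants: 2 (Z)-3-iodobut-2-en-1-ol
Product: 3 (Z)-3-iodobut-2-enal
Conditions: MnO2, CH2Cl2, rt, dark; solution used at once
Reagents that add atoms: none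
Why: Allylic oxidation on MnO2 stops at the enal and leaves the C–I bond alone, and immediate use limits Z/E isomerisation of the iodoenal.

Step 3
Reactants: 4 (S)-4-benzyl-1,3-oxazolidin-2-one; 5 methyl 4-chloro-4-oxobutanoate
Product: 6 methyl 4-[(4S)-4-benzyl-2-oxo-1,3-oxazolidin-3-yl]-4-oxobutanoate
Conditions: n-BuLi, THF, −78 °C; then 5, −78 to 0 °C
Reagents that add atoms: none
Why: N-Acylation of the lithiated oxazolidinone occurs at the acid chloride, which is far more electrophilic than the methyl ester end.

Step 4
Reactants: 6 methyl 4-[(4S)-4-benzyl-2-oxo-1,3-oxazolidin-3-yl]-4-oxobutanoate; 3 (Z)-3-iodobut-2-enal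
Product: 8 trans-lactone imide (4S)-4-benzyl-3-{[(2S,3S)-2-[(1Z)-2-iodoprop-1-en-1-yl]-5-oxooxolan-3-yl]carbonyl}-1,3-oxazolidin-2-one, via syn-aldol hydroxy ester 7 (not isolated)
Conditions: Bu2BOTf, Et3N, CH2Cl2, −78 to 0 °C; 3, −78 to 0 °C; pH 7 buffer, MeOH, H2O2; then p-TsOH (cat.), CH2Cl2, rt
Reagents that add atoms: none
Why: Evans syn aldol, in which the Z boron enolate of the imide reacts through a closed Zimmerman–Traxler chair with one face blocked by the benzyl group of the (S)-auxiliary, sets C7 and C6 together (both S in 7), and the γ-hydroxy ester then closes under acid catalysis to the trans-disubstituted γ-lactone.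

Step 5
Reactants: 8 trans-lactone imide
Product: 9 (2S,3S)-2-[(1Z)-2-iodoprop-1-en-1-yl]-5-oxooxolane-3-carboxylic acid
Conditions: LiOH, H2O2, THF/H2O, 0 °C; Na2SO3; then 1 M HCl
Reagents that add atoms: hydrogen peroxide, OO
Why: Hydroperoxide cleaves the exocyclic imide carbonyl selectively (standard auxiliary removal); any lactone opening is undone on acidification because only the γ-lactone can re-close, and the trans lactone is the stable C7 epimer.

Step 6
Reactants: 9 lactone acid
Product: 11 (2S,3S)-2-[(1Z)-2-iodoprop-1-en-1-yl]-5-oxooxolane-3-carbaldehyde, via acid chloride 10 (not isolated)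
Conditions: (COCl)2, DMF (cat.), CH2Cl2, 0 °C to rt; then LiAlH(OtBu)3, THF, −78 °C; crude aldehyde used directly
Reagents that add atoms: none
Why: Partial reduction of an acid chloride by the hindered hydride LiAlH(OtBu)3 stops at the aldehyde and spares the lactone and the iodoalkene, and because trans is the thermodynamic relation of C6 and C7, enolisation at C7 cannot erode it.

Step 7
Reactants: 11 lactone aldehyde
Product: 12 (4R,5S)-4-[(1R)-1-hydroxybut-3-en-1-yl]-5-[(1Z)-2-iodoprop-1-en-1-yl]oxolan-2-one
Conditions: (+)-Ipc2BOMe (from (−)-α-pinene), allylMgBr, Et2O, 0 °C to rt; then 11, −78 °C; pH 7 buffer, H2O2, MeOH, 0 °C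
Reagents that add atoms: allylmagnesium bromide, C=CC[Mg]Br
Why: Brown allylboration, in which the isopinocampheyl groups steer the allyl group to the Re face of the C8 aldehyde through a chair transition state, sets C8 (R in 12) by reagent control largely independent of the adjacent C7 centre, and the lactone does not react at −78 °C.

Step 8
Reactants: 12 homoallylic alcohol
Product: 13 tert-butyldimethylsilyl ether of 12 at O8
Conditions: t-BuMe2SiOTf, 2,6-lutidine, CH2Cl2, −78 °C
Reagents that add atoms: tert-butyldimethylsilyl triflate, CC(C)(C)[Si](C)(C)OS(=O)(=O)C(F)(F)F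
Why: Silyl triflate silylation caps the hindered secondary alcohol under non-nucleophilic base and at the same time shuts off translactonisation of O8 onto C12.

Step 9
Reactants: 13 silyl ether lactone
Product: 16 α-methylene lactone bearing C11=C13, via Mannich base 14 (not isolated), via ammonium iodide 15 (not isolated)
Conditions: LiN(SiMe3)2, THF, −78 °C; CH2=NMe2 I, −78 °C to rt; MeI, MeOH, rt; NaHCO3, CH2Cl2/H2O, rt
Reagents that add atoms: dimethylmethyleneiminium iodide (Eschenmoser's salt), C=[N+](C)C.[I-]
Why: Eschenmoser methylenation: the lactone enolate is aminomethylated at C11, and quaternisation followed by mild base-induced elimination gives the exocyclic alkene; the amide base is consumed by the lactone α-proton at −78 °C before it can dehydroiodinate the iodoalkene.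

Step 10
Reactants: 16 α-methylene lactone
Product: 17 2-methylene-1,4-diol with free O6–H and O12–H and silylated O8
Conditions: i-Bu2AlH (excess), CH2Cl2, −78 to 0 °C; aq. potassium sodium tartrate
Reagents that add atoms: none
Why: i-Bu2AlH reduces the methylene lactone in the 1,2 sense through the lactol to the diol, without conjugate hydride addition and without touching the iodoalkene, the terminal alkene or the silyl ether.

Step 11
Reactants: 17 diol
Product: 18 bis(triethylsilyl) ether at O6 and O12
Conditions: Et3SiOTf, 2,6-lutidine, CH2Cl2, −78 °C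
Reagents that add atoms: triethylsilyl triflate, CC[Si](CC)(CC)OS(=O)(=O)C(F)(F)F
Why: Double silylation gives two triethylsilyl ethers that can later be removed together while the tert-butyldimethylsilyl ether on O8 stays.

Step 12
Reactants: 18 bis(triethylsilyl) ether
Product: 19 C10 methyl ketone
Conditions: PdCl2 (cat.), Cu(OAc)2 (cat.), O2 (1 atm), DMA/H2O, rt
Reagents that add atoms: water, O
Why: Tsuji–Wacker oxidation by Markovnikov hydroxypalladation of the only monosubstituted alkene gives the methyl ketone; the 1,1-disubstituted and iodo-substituted alkenes are too hindered to compete, divalent palladium does not insert into the C–I bond, and the acetate-buffered medium should spare the triethylsilyl ethers.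

Step 13
Reactants: 20 prop-2-yn-1-ol
Product: 21 (Z)-3-(tributylstannyl)prop-2-en-1-ol
Conditions: LiAlH4, THF, 0 °C to rt; then Bu3SnOTf, −78 °C to rt
Reagents that add atoms: tributyltin triflate, CCCC[Sn](CCCC)(CCCC)OS(=O)(=O)C(F)(F)F
Why: Alkoxide-directed trans-hydroalumination places aluminium on the terminal carbon cis to the CH2O group, and transfer to tin with retention gives the Z vinylstannane that supplies C1–C3.

Step 14
Reactants: 19 iodoalkene methyl ketone; 21 (Z)-3-(tributylstannyl)prop-2-en-1-ol
Product: 22 (2Z,4Z)-dienol
Conditions: Pd2(dba)3 (cat.), AsPh3, CuI, DMF, rt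
Reagents that add atoms: none
Why: Stille coupling: oxidative addition of zerovalent palladium into the C4–I bond, alkenyl transfer from tin (accelerated by CuI) and reductive elimination all go with retention, so the two Z partners should give the 2Z,4Z-diene at room temperature with the ketone untouched.

Step 15
Reactants: 22 (2Z,4Z)-dienol
Product: 23 acyclic keto-dienal (C1 aldehyde, C10 methyl ketone)
Conditions: Dess–Martin periodinane, NaHCO3, CH2Cl2, 0 °C; crude product used at once
Reagents that add atoms: none
Why: Dess–Martin oxidation of the primary dienylic alcohol is fast under buffered, non-acidic conditions, which should keep the 2Z,4Z geometry until the aldehyde enters the coupling.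

Step 16
Reactants: 23 acyclic keto-dienal
Product: 24 ten-membered (1E,2Z,4Z)-triene with silyl ethers on O6, O8 and O12
Conditions: TiCl3(DME)1.5, Zn–Cu couple, DME, 50–60 °C; 23 added by syringe pump over about 30 h (high dilution)
Reagents that add atoms: none
Why: TiCl3 reduced by Zn–Cu gives low-valent titanium that transfers one electron to each carbonyl group of 23; the C1 dienyl ketyl and the C10 ketyl, held on the same titanium surface, combine at C1 and C10 to a titanium pinacolate, and the oxophilic metal then strips both oxygens to leave the C1=C10 alkene (McMurry coupling, closest precedent the titanium keto-aldehyde cyclisations to ten- to fourteen-membered cycloalkenes of the germacrane and humulene type). The ten-membered carbocycle is closed in this single intramolecular C1–C10 ketyl–ketyl union, run by slow addition so that ring closure outruns dimerisation, and it is helped by the Z,Z-diene and the three contiguous substituted centres C6–C8, which fold the chain so that both ends meet. No stereocentre is formed; the one new stereo element is the C1=C10 geometry, fixed in the stepwise C–O cleavage of the pinacolate, where the less strained E,Z,Z ring should be preferred over the Z,Z,Z isomer, any of which would be separated. The step needs chemoselectivity, secured because 23 holds only these two carbonyl groups and every hydroxyl is a silyl ether, and it needs the 2Z,4Z diene to survive, for which the dienylic C1–O bond of the pinacolate should break well below reflux, so that the moderate temperature limits Z/E isomerisation on the Lewis-acidic titanium chlorides and 6π closure of the triene.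

Step 17
Reactants: 24 ten-membered triene
Product: 25 triene diol with free O6–H and O12–H and silylated O8
Conditions: HF·pyridine, pyridine, THF, 0 °C
Reagents that add atoms: none
Why: Buffered fluoride removes the two triethylsilyl ethers, which cleave much faster than the secondary tert-butyldimethylsilyl ether, without exposing the trienyl carbinol at C6 to free acid.

Step 18
Reactants: 25 triene diol
Product: 27 triene 6,12-lactone with silylated O8, via lactol 26 (not isolated)
Conditions: TEMPO (cat.), PhI(OAc)2, CH2Cl2, rt
Reagents that add atoms: none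
Why: Oxoammonium-catalysed oxidative lactonisation: the primary allylic C12 alcohol is oxidised much faster than the secondary C6 alcohol, the enal is trapped by O6 as the five-membered lactol, and a second oxidation gives the α-methylene γ-lactone; O8 is still silylated, so only the 6,12-lactone can form.

Step 19
Reactants: 27 silylated triene lactone
Product: 28 triene lactone with free C8 hydroxyl
Conditions: Bu4NF, AcOH, THF, 0 °C to rt
Reagents that add atoms: none
Why: Acetic acid-buffered fluoride cleaves the remaining silyl ether without adding to the methylene lactone or ionising the allylic lactone C6–O bond.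

Step 20
Reactants: 29 tiglic acid
Product: 30 (E)-2-methylbut-2-en-1-ol
Conditions: LiAlH4, Et2O, 0 °C
Reagents that add atoms: none
Why: Hydride reduction of the conjugated acid occurs at the carboxyl group and leaves the E-trisubstituted alkene unchanged.

Step 21
Reactants: 30 (E)-2-methylbut-2-en-1-ol
Product: 31 [(2R,3R)-2,3-dimethyloxiran-2-yl]methanol
Conditions: Ti(OiPr)4 (cat.), D-(−)-diethyl tartrate (cat.), t-BuOOH, 4 Å molecular sieves, CH2Cl2, −20 °C
Reagents that add atoms: tert-butyl hydroperoxide, CC(C)(C)OO
Why: Sharpless asymmetric epoxidation: the titanium D-tartrate complex delivers oxygen to the face of the E-allylic alcohol that gives the (2R,3R)-epoxy alcohol, which sets both stereocentres of the side chain with the two methyl groups cis.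

Step 22
Reactants: 31 epoxy alcohol
Product: 32 (2S,3R)-2,3-dimethyloxirane-2-carboxylic acid
Conditions: RuCl3 (cat.), NaIO4, CCl4/MeCN/H2O, rt
Reagents that add atoms: water, O
Why: RuO4 formed in situ oxidises the primary alcohol through the aldehyde hydrate to the acid and leaves the trisubstituted epoxide intact; C2 becomes S only through the priority change.

Step 23
Reactants: 28 triene lactone alcohol; 32 (2S,3R)-2,3-dimethyloxirane-2-carboxylic acid
Product: 34 C8 epoxy ester of the triene lactone, via mixed anhydride 33 (not isolated)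
Conditions: 2,4,6-Cl3C6H2COCl, Et3N, toluene, rt; then 28, DMAP, toluene, rt
Reagents that add atoms: none
Why: Yamaguchi esterification: DMAP attacks the mixed anhydride at the aliphatic carbonyl and the acylpyridinium acylates the hindered C8 hydroxyl; the epoxy acid has no α-hydrogen, so its stereocentres cannot epimerise.

Step 24
Reactants: 34 triene epoxy ester
Product: 35 CNP0122107.1
Conditions: mCPBA, CH2Cl2, −20 to 0 °C
Reagents that add atoms: meta-chloroperoxybenzoic acid, O=C(OO)c1cccc(Cl)c1
Why: Prilezhaev epoxidation: the peracid should take the most electron-rich alkene, the trisubstituted C1=C10 end of the triene (C4=C5 is deactivated by the allylic lactone oxygen, the methylene lactone is electron-poor), from the outer face of the ten-membered ring, whose E-alkene stands roughly perpendicular to the mean ring plane with its inner face blocked across the ring, and syn addition to the E-alkene should give the trans (1R,10R)-epoxide.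

**Compound list**
1 | but-2-yn-1-ol | CC#CCO | starting material
2 | (Z)-3-iodobut-2-en-1-ol | C/C(I)=C/CO | intermediate
3 | (Z)-3-iodobut-2-enal | C/C(I)=C/C=O | intermediate
4 | (S)-4-benzyl-1,3-oxazolidin-2-one | O=C1N[C@@H](Cc2ccccc2)CO1 | starting material
5 | methyl 4-chloro-4-oxobutanoate | COC(=O)CCC(=O)Cl | starting material
6 | methyl 4-[(4S)-4-benzyl-2-oxo-1,3-oxazolidin-3-yl]-4-oxobutanoate | COC(=O)CCC(=O)N1[C@@H](Cc2ccccc2)COC1=O | intermediate
7 | syn-aldol hydroxy ester, methyl (3S,4S,5Z)-3-{[(4S)-4-benzyl-2-oxo-1,3-oxazolidin-3-yl]carbonyl}-4-hydroxy-6-iodohept-5-enoate | COC(=O)C[C@@H]([C@H](O)/C=C(C)\I)C(=O)N1[C@@H](Cc2ccccc2)COC1=O | intermediate (not isolated)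
8 | trans-lactone imide, (4S)-4-benzyl-3-{[(2S,3S)-2-[(1Z)-2-iodoprop-1-en-1-yl]-5-oxooxolan-3-yl]carbonyl}-1,3-oxazolidin-2-one | O=C1C[C@H](C(=O)N2[C@@H](Cc3ccccc3)COC2=O)[C@@H](/C=C(C)\I)O1 | intermediate
9 | (2S,3S)-2-[(1Z)-2-iodoprop-1-en-1-yl]-5-oxooxolane-3-carboxylic acid | O=C1C[C@H](C(=O)O)[C@@H](/C=C(C)\I)O1 | intermediate
10 | acid chloride of 9 | O=C1C[C@H](C(=O)Cl)[C@@H](/C=C(C)\I)O1 | intermediate (not isolated)
11 | (2S,3S)-2-[(1Z)-2-iodoprop-1-en-1-yl]-5-oxooxolane-3-carbaldehyde | O=C1C[C@H](C=O)[C@@H](/C=C(C)\I)O1 | intermediate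
12 | (4R,5S)-4-[(1R)-1-hydroxybut-3-en-1-yl]-5-[(1Z)-2-iodoprop-1-en-1-yl]oxolan-2-one | O=C1C[C@H]([C@H](O)CC=C)[C@@H](/C=C(C)\I)O1 | intermediate
13 | O8 tert-butyldimethylsilyl ether of 12 (same configuration at C6, C7, C8) | O=C1C[C@H]([C@H](O[Si](C)(C)C(C)(C)C)CC=C)[C@@H](/C=C(C)\I)O1 | intermediate
14 | Mannich base, 13 with CH2NMe2 on C11 (C11 epimers) | O=C1C(CN(C)C)[C@H]([C@H](O[Si](C)(C)C(C)(C)C)CC=C)[C@@H](/C=C(C)\I)O1 | intermediate (not isolated)
15 | trimethylammonium iodide of 14 | O=C1C(C[N+](C)(C)C)[C@H]([C@H](O[Si](C)(C)C(C)(C)C)CC=C)[C@@H](/C=C(C)\I)O1.[I-] | intermediate (not isolated)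
16 | α-methylene lactone (13 with exocyclic C11=C13) | C=C1C(=O)O[C@H](/C=C(C)\I)[C@H]1[C@H](O[Si](C)(C)C(C)(C)C)CC=C | intermediate
17 | 2-methylene-1,4-diol (O6–H, O12–H free, O8 silylated) | C=C(CO)[C@H]([C@H](O[Si](C)(C)C(C)(C)C)CC=C)[C@H](O)/C=C(C)\I | intermediate
18 | O6,O12-bis(triethylsilyl) ether of 17 | C=C(CO[Si](CC)(CC)CC)[C@H]([C@H](O[Si](C)(C)C(C)(C)C)CC=C)[C@H](O[Si](CC)(CC)CC)/C=C(C)\I | intermediate
19 | C10 methyl ketone with (Z)-iodoalkene | C=C(CO[Si](CC)(CC)CC)[C@H]([C@H](O[Si](C)(C)C(C)(C)C)CC(C)=O)[C@H](O[Si](CC)(CC)CC)/C=C(C)\I | intermediate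
20 | prop-2-yn-1-ol | C#CCO | starting material
21 | (Z)-3-(tributylstannyl)prop-2-en-1-ol | CCCC[Sn](CCCC)(CCCC)/C=C\CO | intermediate
22 | (2Z,4Z)-dienol with C10 ketone | C=C(CO[Si](CC)(CC)CC)[C@H]([C@H](O[Si](C)(C)C(C)(C)C)CC(C)=O)[C@H](O[Si](CC)(CC)CC)/C=C(C)\C=C/CO | intermediate
23 | acyclic (2Z,4Z)-keto-dienal | C=C(CO[Si](CC)(CC)CC)[C@H]([C@H](O[Si](C)(C)C(C)(C)C)CC(C)=O)[C@H](O[Si](CC)(CC)CC)/C=C(C)\C=C/C=O | intermediate
24 | ten-membered (1E,2Z,4Z)-triene, O6/O12 triethylsilyl, O8 tert-butyldimethylsilyl | C=C(CO[Si](CC)(CC)CC)[C@H]1[C@H](O[Si](CC)(CC)CC)/C=C(C)\C=C/C=C(C)/C[C@H]1O[Si](C)(C)C(C)(C)C | intermediate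
25 | triene diol (O6–H, O12–H free) | C=C(CO)[C@H]1[C@H](O)/C=C(C)\C=C/C=C(C)/C[C@H]1O[Si](C)(C)C(C)(C)C | intermediate
26 | lactol (C12 hemiacetal closed to O6, C12 epimers) | C=C1C(O)O[C@@H]2/C=C(C)\C=C/C=C(C)/C[C@@H](O[Si](C)(C)C(C)(C)C)[C@@H]12 | intermediate (not isolated)
27 | triene 6,12-lactone, O8 silylated | C=C1C(=O)O[C@@H]2/C=C(C)\C=C/C=C(C)/C[C@@H](O[Si](C)(C)C(C)(C)C)[C@@H]12 | intermediate
28 | triene 6,12-lactone, C8 hydroxyl free | C=C1C(=O)O[C@@H]2/C=C(C)\C=C/C=C(C)/C[C@@H](O)[C@@H]12 | intermediate
29 | tiglic acid, (E)-2-methylbut-2-enoic acid | C/C=C(\C)C(=O)O | starting material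
30 | (E)-2-methylbut-2-en-1-ol | C/C=C(\C)CO | intermediate
31 | [(2R,3R)-2,3-dimethyloxiran-2-yl]methanol | OC[C@@]1(C)O[C@@H]1C | intermediate
32 | (2S,3R)-2,3-dimethyloxirane-2-carboxylic acid | OC(=O)[C@@]1(C)O[C@@H]1C | intermediate
33 | mixed anhydride of 32 with 2,4,6-trichlorobenzoic acid | O=C(OC(=O)[C@@]1(C)O[C@@H]1C)c1c(Cl)cc(Cl)cc1Cl | intermediate (not isolated)
34 | triene lactone C8 (2S,3R)-2,3-dimethyloxirane-2-carboxylate | C=C1C(=O)O[C@@H]2/C=C(C)\C=C/C=C(C)/C[C@@H](OC(=O)[C@@]3(C)O[C@@H]3C)[C@@H]12 | intermediate
35 | CNP0122107.1 | C=C1C(=O)O[C@@H]2/C=C(C)\C=C/[C@H]3O[C@]3(C)C[C@@H](OC(=O)[C@@]3(C)O[C@@H]3C)[C@@H]12 | target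

**Step count and risks**
Total step count: 24. Longest linear sequence: 19 steps (1, 2, 4–12, 14–19, 23, 24).

Steps most likely to fail:

1. Step 16. The vinylogous C1 ketyl may be reduced further with loss of the C6 silyloxy group, the 2Z bond may isomerise on the Lewis-acidic titanium chlorides, or the E,Z,Z-triene may undergo 6π ring closure at the temperature needed to deoxygenate the pinacolate. Fallback: setting out from 23, SmI2 (THF, t-BuOH, −78 to 0 °C, high dilution) should stop the coupling at the pinacol stage and give the ten-membered 1,10-diol F1 without heating. Thiophosgene and DMAP (CH2Cl2, 0 °C) would convert it to the cyclic thionocarbonate F2, and 1,3-dimethyl-2-phenyl-1,3,2-diazaphospholidine (THF, 25–40 °C) would effect the stereospecific syn-elimination of a Corey–Winter olefination, which comes back to the route at 24. Only diols in which C2 and C9 sit trans on the thionocarbonate ring (F1 as drawn, or its C1,C10-bis-epimer) lead to the E alkene; a cis isomer would be separated at the diol stage.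

2. Step 24. Facial selectivity of the peracid on the flexible ten-membered triene may be poor, or C4=C5 may compete. Fallback: setting out from 28, a Shi epoxidation (D-fructose-derived ketone, KHSO5 as Oxone, K2CO3 buffer, MeCN/dimethoxymethane/H2O, 0 °C) would place the oxygen under reagent control. By analogy with simple E-alkenes, this ketone is expected to give the (1R,10R)-oxide, the epoxy alcohol F3. Yamaguchi acylation of F3 with anhydride 33 (from 32, as in step 23) then comes back to the route at 35.

3. Step 15. The 2Z bond may isomerise, or the cis-dienal may close to a 2H-pyran, while the dienol is oxidised and the dienal handled. Fallback: setting out from 21, MnO2 (CH2Cl2, rt) would give (Z)-3-(tributylstannyl)prop-2-enal F4, and Stille coupling of F4 with 19 under the conditions of step 14 would deliver the aldehyde with the diene in one operation, without an oxidation on the diene. This comes back to the route at 23, which is passed on crude to step 16.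

Further compounds
F1 | step 16 | 1,10-pinacol diol of the ten-membered diene (C1–OH, C10–OH) | C=C(CO[Si](CC)(CC)CC)[C@H]1[C@H](O[Si](CC)(CC)CC)/C=C(C)\C=C/[C@@H](O)[C@](C)(O)C[C@H]1O[Si](C)(C)C(C)(C)C
F2 | step 16 | cyclic 1,10-thionocarbonate of F1 | C=C(CO[Si](CC)(CC)CC)[C@H]1[C@H](O[Si](CC)(CC)CC)/C=C(C)\C=C/[C@H]2OC(=S)O[C@]2(C)C[C@H]1O[Si](C)(C)C(C)(C)C
F3 | step 24 | (1R,10R)-1,10-epoxy lactone with free C8 hydroxyl | C=C1C(=O)O[C@@H]2/C=C(C)\C=C/[C@H]3O[C@]3(C)C[C@@H](O)[C@@H]12
F4 | step 15 | (Z)-3-(tributylstannyl)prop-2-enal | CCCC[Sn](CCCC)(CCCC)/C=C\C=O
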